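## The problem

5'-Methoxyhydnocarpin (22) joins a 5,7-dihydroxyflavone (rings A and C) through the C2–C1' bond to a ring B that is fused through O3' and O4' to a 1,4-dioxane. Cα (on O3') carries the guaiacyl group, Cβ (on O4') the hydroxymethyl group, and C5' a methoxy group. The synthesis must fix this regiochemistry of the dioxane, because the isomer with the aryl group next to O4' would be just as stable, and it must deliver the trans pair Cα(R)/Cβ(R) as one enantiomer. The two stereocenters are neighbours and the trans ring is the thermodynamic one, so either centre can steer the other, but the absolute sense has to come from a reagent or an auxiliary. The fragile features are the p-hydroxybenzylic aryl ether at Cα (quinone methide under base when the phenol is free, benzylic cation under strong acid, hydrogenolysis), the oxidisable phloroglucinol ring A, and the pyranone ring C, which hard nucleophiles open. Ring A (C4a, C5, C6, C7, C8, C8a) is a phloroglucinol, a folded triketide, fused to ring C, and C4a is the α-carbon of the vinylogous ester O1–C8a=C4a–C4=O. If ring C is present first as a 4-pyranone with a 3-oxobutanoate chain on C8a, ionisation at C8 makes C4a a carbon nucleophile six atoms from the ester carbon C5, so one Claisen closure and tautomerisation can build ring A with no protecting group on it.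

## Retrosynthesis

**22 to 21 (protecting groups).** The guaiacyl phenol and the primary alcohol of 22 are traced back to the two benzyl ethers of 21. The phenol must stay capped through every basic step, since a free p-hydroxybenzyl aryl ether opens to a quinone methide. Benzyl is preferred to acetal or silyl groups because it survives amide bases, the acid that makes ring C and the magnesium alkoxide of the key step, and because both ethers fall in one hydrogenolysis. The forward step only has to spare the C2=C3 bond and the cyclic Cα–O bond.

**21 to 20 (C4a–C5, ring A).** Cutting ring A at C4a–C5 turns the phloroglucinol into the methyl 3-oxobutanoate chain of pyranone 20. This is the one ring A bond that pairs a carbon already conjugated to the C4 carbonyl (donor) with an ester (acceptor). Cuts at C5–C6 or C7–C8 would need the ring as acceptor, and the classical cut through ring C would need a protected phloroacetophenone. Precursor 20 is one ring simpler and has no phenol to protect. The forward reaction asks a carbon of an intact pyranone to act as a Claisen donor, which is untested, so the route keeps a conventional bypass from 10.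

**20 to 16 and 17, then 16 to 14 (C6–C7 and C7–C8).** The keto ester is cut at C6–C7 into acid 16 and potassium methyl malonate 17, joined by decarboxylative acylation under nearly neutral magnesium conditions, which tolerates two very acidic methylenes. Acid 16 is cut at C7–C8 to the 6-methylpyranone 14 by lateral carboxylation. Attaching the four-carbon unit in one step would need an acyl donor with its own acidic methylene, so two clean steps are preferred.

**14 to 13 to 10 and 11 (ring C).** The O1–C8a bond is cut to triketone 13 (acid cyclodehydration), and the C2–C3 bond to the ring B methyl ester 10 and acetylacetone 11 (acylation of the diketone dianion). All five carbons C3, C4, C4a, C8a and C8 come from one commodity, and because the triketone is symmetric about C4 only one pyranone can form. The forward steps need 10 to carry a single ester and no acid-labile group.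

**10 to 9 (O3'–C3').** The dioxane is opened at the aryl C–O bond, not at O–Cα or O–Cβ. The forward closure, a copper-catalysed etherification of the Cα carbinol by the ring B bromide, therefore breaks no bond at a stereocenter and carries the acyclic configuration into the ring with retention. The bromine sits ortho to the phenolic oxygen, exactly where bromination of a vanillate places it, so ring B comes as phenol 1.

**9 to 7 to 6 to 3 and 4 (Cα–Cβ).** The primary benzyl ether of 9 goes back to diol 7, the diol to imide 6 by reductive removal of the auxiliary, and 6 is cut at Cα–Cβ. The forward reaction is a syn-selective glycolate-type aldol between the boron enolate 5 of imide 3 and O-benzylvanillin 4. It forms the only C–C bond of the lignan half and both stereocenters at once under auxiliary control, and the syn adduct is the one that a retentive ring closure turns into the trans dioxane. Reduction gives the hydroxymethyl oxidation state directly and leaves the ring B ester as the only ester for the later acylation.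

**3 to 1 and 2 (O4'–CH2).** Alkylation of phenol 1 with the chloroacetyl imide 2 fixes the regiochemistry from the start: the phenolic oxygen para to the ester becomes O4', bonded to the future Cβ.

## Roads not taken

**Alternative 1:** The cut is O3'–Cα of the dioxane at the stage of a ring B aldehyde. Aqueous CF3CO2H would strip the methoxymethyl groups of the acyclic carbinol A1 (Cβ defined, either epimer at Cα), ionise the benzylic carbinol and let the freed C3' hydroxyl close the ring to the trans-(2R,3R)-benzodioxane aldehyde A2.
- Merits: the closure is stereoconvergent, so only Cβ has to be set; deprotection and ring formation are one operation; the reaction type is well known.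
- Weak points: it solves only the lignan half. A2, with a free phenol and a free alcohol, must still be taken to the flavone by chalcone or diketone chemistry with a protected phloroacetophenone, so ring A protection and re-protection of A2 return. Cβ must be set by a separate displacement. The cation meets two electron-rich rings and an aldehyde.
- Comparison: for the dioxane alone this closure is the more forgiving one, better than step 5 below, since it needs no metal-catalysed coupling and is indifferent to the Cα configuration. It is therefore kept as the fallback for step 5. The chosen plan sets against it one aldol that fixes both centres, no deprotection and re-protection cycle, and a ring A that never needs protecting.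

**Alternative 2:** The cuts are O3'–Cα and C4'–O in one cascade. The caesium phenoxide of bromophenol A3 (Cs2CO3) would open the cis-glycidate A4 at the benzylic carbon with inversion, and the released Cβ alkoxide would be arylated at C4'–Br under CuI (monovalent copper) to give the trans diester A5.
- Merits: two C–O bonds, the ring and the relay of both stereocenters in one flask.
- Weak points: A3 has bromine between two oxygens, a pattern that direct bromination does not give (it gives the isomer used here, 1). Enantiopure A4 needs several steps. The alkoxide to be arylated lies next to an ester (retro-aldol and epimerisation under hot carbonate) and must attack a bromide with two ortho substituents. The two esters of A5 must then be told apart, and the flavone is still to be built.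
- Comparison: in bonds formed per step the cascade is better than steps 2 to 5 here, and with A3 and A4 on the shelf it would be shorter. The chosen plan answers with a commercial ring B phenol, a coupling at a bromide with one ortho substituent by an alkoxide that has no carbonyl nearby, and a hydroxymethyl group that arrives at the right oxidation level.

**Alternative 3:** The cuts are C4a–C4, C4–C3 and O1–C2: ring C from two finished halves. Iodophenol A6 and alkyne A7 would be joined in a carbonylative three-component annulation under PdCl2(PPh3)2 and diethylamine to give the fully protected flavone A8.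
- Merits: it is the most convergent plan, and the reaction type is known for flavones, which the chosen key step is not. In precedent this road is ahead.
- Weak points: A6 is a very electron-rich iodide flanked by two oxygens, so oxidative addition to zerovalent palladium and acyl formation are slow, and direct alkynylation to a 2-arylbenzofuran competes. The ynone can close 5-exo to an aurone instead of 6-endo. Mono-iodination of a partly protected phloroglucinol is a regiochemical problem. Ring A carries two protecting groups on and off, A7 needs an aldehyde-to-alkyne homologation, and a pressurised toxic gas is required.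
- Comparison: the chosen plan gives up convergence and precedent. It sets against them a ring A without protecting groups, a closure with only one possible ring size, cheap two- and five-carbon building blocks, and a conventional diketone route from 10 as a safety net.

Key step: step 10

Assumption: phenol 1 and chloroacetyl imide 2 are taken as catalogue compounds; each is otherwise one standard step from a commodity (bromination of methyl vanillate; N-acylation of (S)-4-benzyloxazolidin-2-one with chloroacetyl chloride), which would not change the chemistry that follows.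

In the names below, BD is the (2R,3R)-3-[4-(benzyloxy)-3-methoxyphenyl]-2-[(benzyloxy)methyl]-8-methoxy-2,3-dihydro-1,4-benzodioxin-6-yl group of compound 10.

## Route

Step 1
Reactants: 1 methyl 3-bromo-4-hydroxy-5-methoxybenzoate; 2 (4S)-4-benzyl-3-(chloroacetyl)-1,3-oxazolidin-2-one
Product: 3 methyl 4-{2-[(4S)-4-benzyl-2-oxo-1,3-oxazolidin-3-yl]-2-oxoethoxy}-3-bromo-5-methoxybenzoate
Conditions: K2CO3, NaI (cat.), acetone, 50 °C
Reagents that add atoms: none
Why: Williamson O-alkylation (SN2) of an acidic, weakly basic phenoxide by an α-halo imide; the mild carbonate base leaves the imide and the methyl ester untouched.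

Step 2
Reactants: 3 methyl 4-{2-[(4S)-4-benzyl-2-oxo-1,3-oxazolidin-3-yl]-2-oxoethoxy}-3-bromo-5-methoxybenzoate; 4 4-(benzyloxy)-3-methoxybenzaldehyde
Product: 6 (4S)-4-benzyl-3-{(2S,3R)-3-[4-(benzyloxy)-3-methoxyphenyl]-2-[2-bromo-6-methoxy-4-(methoxycarbonyl)phenoxy]-3-hydroxypropanoyl}-1,3-oxazolidin-2-one, via dibutylboron Z-enolate 5 (not isolated)
Conditions: Bu2BOTf, iPr2NEt, CH2Cl2, −78 to 0 °C; then 4, −78 to 0 °C; pH 7 buffer, MeOH, 30% H2O2, 0 °C
Reagents that add atoms: none
Why: Evans syn-aldol of a glycolate-type imide: the Z-boron enolate reacts through a closed Zimmerman–Traxler transition state in which the benzyl group of the (S)-auxiliary shields one enolate face, so Cα (R) and Cβ are set together in the syn relation that later becomes the trans ring; aryloxyacetyl imides are known partners in this reaction.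

Step 3
Reactants: 6 (4S)-4-benzyl-3-{(2S,3R)-3-[4-(benzyloxy)-3-methoxyphenyl]-2-[2-bromo-6-methoxy-4-(methoxycarbonyl)phenoxy]-3-hydroxypropanoyl}-1,3-oxazolidin-2-one
Product: 7 methyl 4-{[(1R,2R)-1-[4-(benzyloxy)-3-methoxyphenyl]-1,3-dihydroxypropan-2-yl]oxy}-3-bromo-5-methoxybenzoate
Conditions: NaBH4, THF/H2O (4:1), 0 °C to rt
Reagents that add atoms: none
Why: Reductive cleavage of the N-acyl oxazolidinone at the activated exocyclic carbonyl; NaBH4 leaves the aromatic methyl ester and the aryl bromide alone, and no stereocenter is touched (the Cβ descriptor changes only because the carbonyl becomes CH2OH).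

Step 4
Reactants: 7 methyl 4-{[(1R,2R)-1-[4-(benzyloxy)-3-methoxyphenyl]-1,3-dihydroxypropan-2-yl]oxy}-3-bromo-5-methoxybenzoate
Product: 9 methyl 4-{[(1R,2R)-3-(benzyloxy)-1-[4-(benzyloxy)-3-methoxyphenyl]-1-hydroxypropan-2-yl]oxy}-3-bromo-5-methoxybenzoate, via dibutylstannylene acetal 8 (not isolated)
Conditions: Bu2SnO, toluene, reflux (Dean–Stark); then BnBr, Bu4NBr (cat.), 90 °C
Reagents that add atoms: benzyl bromide, BrCc1ccccc1
Why: Stannylene-acetal-directed mono-alkylation of a 1,3-diol: in the six-membered dibutylstannylene the less hindered primary oxygen is benzylated and the benzylic carbinol stays free.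

Step 5
Reactants: 9 methyl 4-{[(1R,2R)-3-(benzyloxy)-1-[4-(benzyloxy)-3-methoxyphenyl]-1-hydroxypropan-2-yl]oxy}-3-bromo-5-methoxybenzoate
Product: 10 methyl (2R,3R)-3-[4-(benzyloxy)-3-methoxyphenyl]-2-[(benzyloxy)methyl]-8-methoxy-2,3-dihydro-1,4-benzodioxine-6-carboxylate (BD–CO2Me)
Conditions: CuI (10 mol%), 1,10-phenanthroline (20 mol%), Cs2CO3, toluene, 110 °C
Reagents that add atoms: none
Why: Intramolecular Ullmann-type etherification (copper-catalysed O-arylation of a secondary alcohol by an aryl bromide) closes the six-membered dioxane; the carbinol C–O bond is never broken, so Cα keeps the R configuration and the syn aldol relation becomes the trans ring.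

Step 6
Reactants: 10 BD–CO2Me; 11 pentane-2,4-dione (acetylacetone)
Product: 13 1-BD-hexane-1,3,5-trione, via dilithio acetylacetonate 12 (not isolated)
Conditions: 11 (3 equiv), LiN(iPr)2 (6 equiv), THF, 0 °C; then 10, 0 °C to rt; 1 M HCl
Reagents that add atoms: none
Why: Claisen-type acylation of the terminal carbanion of a β-diketone dianion by an aromatic ester; excess dianion absorbs the acidic protons of the triketone as it forms, and 10 has no other electrophilic or acidic site.

Step 7
Reactants: 13 1-BD-hexane-1,3,5-trione
Product: 14 2-BD-6-methyl-4H-pyran-4-one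
Conditions: TsOH·H2O (20 mol%), toluene, 80 °C
Reagents that add atoms: none
Why: Acid-catalysed cyclodehydration of a 1,3,5-triketone to a 4-pyranone (enol oxygen adds to the far carbonyl, water is lost); the triketone is symmetric about the central carbonyl so only one pyranone can form, and the benzyl ethers and the trans dioxane are stable to catalytic sulfonic acid.

Step 8
Reactants: 14 2-BD-6-methyl-4H-pyran-4-one
Product: 16 (6-BD-4-oxo-4H-pyran-2-yl)acetic acid, via lithiated pyranone 15 (not isolated)
Conditions: LiN(SiMe3)2 (2.1 equiv), THF, −78 °C; CO2 (excess), −78 to 0 °C; 1 M HCl to pH 3, 0 °C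
Reagents that add atoms: carbon dioxide, O=C=O
Why: Lateral (γ) deprotonation of the 6-methyl group of a 4-pyranone gives the vinylogous enolate, which is carboxylated at the exocyclic carbon; the second equivalent of base takes up the more acidic methylene of the carboxylate so that it does not quench unreacted anion.

Step 9
Reactants: 16 (6-BD-4-oxo-4H-pyran-2-yl)acetic acid; 17 potassium 3-methoxy-3-oxopropanoate (potassium methyl malonate)
Product: 20 methyl 4-(6-BD-4-oxo-4H-pyran-2-yl)-3-oxobutanoate, via acyl imidazolide 18 (not isolated), via acylmalonic half-ester 19 (not isolated)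
Conditions: 1,1'-carbonyldiimidazole, THF, rt; then 17, MgCl2, Et3N, MeCN/THF, rt to 40 °C; 1 M HCl
Reagents that add atoms: none
Why: Masamune–Brooks homologation: the acyl imidazolide is C-acylated by the magnesium enolate of the malonate half-ester and the adduct loses CO2, giving the β-keto ester under nearly neutral conditions that an arylacetic-type acid tolerates.

Step 10
Reactants: 20 methyl 4-(6-BD-4-oxo-4H-pyran-2-yl)-3-oxobutanoate
Product: 21 2-BD-5,7-dihydroxy-4H-chromen-4-one
Conditions: Mg(OMe)2 (4 equiv), MeOH/THF (3:1), 65 °C; then 1 M HCl, 0 °C to rt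
Reagents that add atoms: none
Why: Proposed new method: Mg(OMe)2 ionises the C8 methylene to a magnesium dienolate delocalised through C8a=C4a into the C4 carbonyl, so that C4a (C3 of the pyranone, the α-carbon of the vinylogous ester) attacks the magnesium-bound ester carbon C5; loss of methoxide and enolisation of the cyclic triketone give the aromatic 5,7-diol, held as a magnesium chelate between the C5 oxygen and the C4 carbonyl until acidification. The closest known reaction types are the magnesium-alkoxide-promoted Claisen cyclisation of 3,5,7-triketo esters to acylphloroglucinols and the γ-deprotonation of 2-alkyl-4-pyranones, but a Claisen closure onto a ring carbon of an intact pyranone has not been shown. Ring A closes in a 6-(enolexo)-exo-trig mode. No stereocenter is formed, and Cα and Cβ are safe because neither bears an acidic hydrogen and the capped phenol cannot form a quinone methide. The step needs C-acylation at C4a in preference to methoxide addition to the pyranone and to retro-Claisen cleavage of the keto ester. The substrate secures this because both activated methylenes ionise first, making ring and chain anionic and poor acceptors for methoxide, while C4a is the only nucleophilic atom that reaches C5 through a six-membered array (attack from C8 or from the C4 oxygen would need a four- or an eight-membered ring). Aromatisation and chelation make the closure irreversible, and the methyl ester in methanol cannot scramble.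

Step 11
Reactants: 21 2-BD-5,7-dihydroxy-4H-chromen-4-one
Product: 22 5'-methoxyhydnocarpin, 5,7-dihydroxy-2-[(2R,3R)-3-(4-hydroxy-3-methoxyphenyl)-2-(hydroxymethyl)-8-methoxy-2,3-dihydro-1,4-benzodioxin-6-yl]-4H-chromen-4-one
Conditions: H2 (1 atm), 10% Pd/C, THF/MeOH, rt
Reagents that add atoms: none
Why: Catalytic hydrogenolysis of one aryl benzyl ether and one primary alkyl benzyl ether; the flavone C2=C3 bond and the cyclic benzylic aryl ether of the dioxane react much more slowly, so the reaction is stopped after uptake of two equivalents of H2.

## Compound list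

1 | methyl 3-bromo-4-hydroxy-5-methoxybenzoate | COC(=O)c1cc(Br)c(O)c(OC)c1 | starting material
2 | (4S)-4-benzyl-3-(chloroacetyl)-1,3-oxazolidin-2-one | O=C(CCl)N1C(=O)OC[C@@H]1Cc1ccccc1 | starting material
3 | methyl 4-{2-[(4S)-4-benzyl-2-oxo-1,3-oxazolidin-3-yl]-2-oxoethoxy}-3-bromo-5-methoxybenzoate | COC(=O)c1cc(Br)c(OCC(=O)N2C(=O)OC[C@@H]2Cc2ccccc2)c(OC)c1 | intermediate
4 | 4-(benzyloxy)-3-methoxybenzaldehyde | COc1cc(C=O)ccc1OCc1ccccc1 | starting material
5 | dibutylboron Z-enolate of 3 | CCCCB(CCCC)O/C(=C\Oc1c(Br)cc(C(=O)OC)cc1OC)N1C(=O)OC[C@@H]1Cc1ccccc1 | intermediate (not isolated)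
6 | (4S)-4-benzyl-3-{(2S,3R)-3-[4-(benzyloxy)-3-methoxyphenyl]-2-[2-bromo-6-methoxy-4-(methoxycarbonyl)phenoxy]-3-hydroxypropanoyl}-1,3-oxazolidin-2-one | COc1cc([C@@H](O)[C@H](Oc2c(Br)cc(C(=O)OC)cc2OC)C(=O)N2C(=O)OC[C@@H]2Cc2ccccc2)ccc1OCc1ccccc1 | intermediate
7 | methyl 4-{[(1R,2R)-1-[4-(benzyloxy)-3-methoxyphenyl]-1,3-dihydroxypropan-2-yl]oxy}-3-bromo-5-methoxybenzoate | COc1cc([C@@H](O)[C@H](Oc2c(Br)cc(C(=O)OC)cc2OC)CO)ccc1OCc1ccccc1 | intermediate
8 | dibutylstannylene acetal of 7, methyl 4-{[(4R,5R)-4-[4-(benzyloxy)-3-methoxyphenyl]-2,2-dibutyl-1,3,2-dioxastanninan-5-yl]oxy}-3-bromo-5-methoxybenzoate | COc1cc([C@H]2O[Sn](CCCC)(CCCC)OC[C@H]2Oc2c(Br)cc(C(=O)OC)cc2OC)ccc1OCc1ccccc1 | intermediate (not isolated)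
9 | methyl 4-{[(1R,2R)-3-(benzyloxy)-1-[4-(benzyloxy)-3-methoxyphenyl]-1-hydroxypropan-2-yl]oxy}-3-bromo-5-methoxybenzoate | COc1cc([C@@H](O)[C@H](Oc2c(Br)cc(C(=O)OC)cc2OC)COCc2ccccc2)ccc1OCc1ccccc1 | intermediate
10 | methyl (2R,3R)-3-[4-(benzyloxy)-3-methoxyphenyl]-2-[(benzyloxy)methyl]-8-methoxy-2,3-dihydro-1,4-benzodioxine-6-carboxylate (BD–CO2Me) | COc1cc([C@H]2Oc3cc(C(=O)OC)cc(OC)c3O[C@@H]2COCc2ccccc2)ccc1OCc1ccccc1 | intermediate
11 | pentane-2,4-dione (acetylacetone) | CC(=O)CC(C)=O | starting material
12 | dilithio acetylacetonate | [Li+].[Li+].C=C([O-])C=C(C)[O-] | intermediate (not isolated)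
13 | 1-BD-hexane-1,3,5-trione | COc1cc([C@H]2Oc3cc(C(=O)CC(=O)CC(C)=O)cc(OC)c3O[C@@H]2COCc2ccccc2)ccc1OCc1ccccc1 | intermediate
14 | 2-BD-6-methyl-4H-pyran-4-one | COc1cc([C@H]2Oc3cc(-c4cc(=O)cc(C)o4)cc(OC)c3O[C@@H]2COCc2ccccc2)ccc1OCc1ccccc1 | intermediate
15 | lithiated pyranone (lithium 2-BD-6-methylidene-6H-pyran-4-olate) | [Li+].COc1cc([C@H]2Oc3cc(C4=CC([O-])=CC(=C)O4)cc(OC)c3O[C@@H]2COCc2ccccc2)ccc1OCc1ccccc1 | intermediate (not isolated)
16 | (6-BD-4-oxo-4H-pyran-2-yl)acetic acid | COc1cc([C@H]2Oc3cc(-c4cc(=O)cc(CC(=O)O)o4)cc(OC)c3O[C@@H]2COCc2ccccc2)ccc1OCc1ccccc1 | intermediate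
17 | potassium 3-methoxy-3-oxopropanoate (potassium methyl malonate) | COC(=O)CC(=O)[O-].[K+] | starting material
18 | acyl imidazolide of 16, 2-BD-6-[2-(imidazol-1-yl)-2-oxoethyl]-4H-pyran-4-one | COc1cc([C@H]2Oc3cc(-c4cc(=O)cc(CC(=O)n5ccnc5)o4)cc(OC)c3O[C@@H]2COCc2ccccc2)ccc1OCc1ccccc1 | intermediate (not isolated)
19 | acylmalonic half-ester, 2-(methoxycarbonyl)-3-oxo-4-(6-BD-4-oxo-4H-pyran-2-yl)butanoic acid | COc1cc([C@H]2Oc3cc(-c4cc(=O)cc(CC(=O)C(C(=O)O)C(=O)OC)o4)cc(OC)c3O[C@@H]2COCc2ccccc2)ccc1OCc1ccccc1 | intermediate (not isolated)
20 | methyl 4-(6-BD-4-oxo-4H-pyran-2-yl)-3-oxobutanoate | COc1cc([C@H]2Oc3cc(-c4cc(=O)cc(CC(=O)CC(=O)OC)o4)cc(OC)c3O[C@@H]2COCc2ccccc2)ccc1OCc1ccccc1 | intermediate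
21 | 2-BD-5,7-dihydroxy-4H-chromen-4-one | COc1cc([C@H]2Oc3cc(-c4cc(=O)c5c(O)cc(O)cc5o4)cc(OC)c3O[C@@H]2COCc2ccccc2)ccc1OCc1ccccc1 | intermediate
22 | 5'-methoxyhydnocarpin | COc1cc([C@H]2Oc3cc(-c4cc(=O)c5c(O)cc(O)cc5o4)cc(OC)c3O[C@@H]2CO)ccc1O | target

## Step count and least certain steps

Total: 11 steps. Longest linear sequence: 11 steps (from 1; compounds 2, 4, 11 and 17 enter along the line).

**Step 10 (key step, proposed new method).**
- What may go wrong: the ester may fail to be attacked, because ionisation at C6 (the β-keto ester methylene) removes the electrophilicity of C5 and competes with the C8 dienolate that the closure needs. On forcing, methoxide addition to C2 or C8a can open the pyranone and let the freed polyketone fold by aldol paths, or retro-Claisen cleavage can shorten the chain.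
- Fallback (known chemistry), from 10 back to 21: hydrolysis of 10 (LiOH, THF/H2O) gives the benzodioxane carboxylic acid F1, which (COCl)2 with a trace of DMF turns into the acid chloride F2. C-aroylation of the lithium polyanion of 2',4',6'-trihydroxyacetophenone (LiN(SiMe3)2, THF, −78 °C to rt) with F2 gives the 1,3-diketone F3, the intermediate of a Baker–Venkataraman flavone synthesis. Cyclodehydration (TsOH·H2O, toluene, 80 °C) closes ring C and gives 21. Ring A is then bought and ring C made last.
- An opened chain in step 10 that still closes C4a–C5 would itself arrive at F3 and could be funnelled to 21 by the same acid treatment.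

**Step 5 (copper-catalysed ring closure).**
- What may go wrong: oxidative addition of monovalent copper to an electron-rich bromide may be slow. The caesium alkoxide is then exposed at 110 °C, where migration of ring B from the Cβ oxygen to the Cα oxygen (Smiles rearrangement, which would scramble the regiochemistry) or displacement of the aryloxide by the alkoxide (epoxide formation) can take over.
- Fallback, from 9 back to 10, replacing the aryl C–O coupling by a cationic closure at Cα: Miyaura borylation of 9 (PdCl2(dppf), B2pin2, KOAc, dioxane, 80 °C) gives the pinacol boronate F4, and oxidation (NaBO3·4H2O, THF/H2O, rt) gives the phenol F5. BF3·OEt2 in CH2Cl2 at −20 °C ionises the p-alkoxybenzylic carbinol, and the C3' hydroxyl traps the cation to give the thermodynamically preferred trans ring 10 whatever the fidelity at Cα, since Cβ is fixed.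

**Step 8 (lateral carboxylation).**
- What may go wrong: the amide base may deprotonate a ring position or add to the pyranone, and proton transfer from the newly formed, more acidic methylene to unreacted anion may stop the conversion.
- Fallback, from 10 back to 16, bringing in the carboxyl carbon before ring C exists: acylation of the trianion of methyl 3,5-dioxohexanoate (LiN(iPr)2, 3 equiv, THF, 0 °C) with 10 gives the triketo ester F6. Acid cyclodehydration (TsOH·H2O, toluene, 80 °C) gives the methyl pyranonylacetate F7, and mild hydrolysis (LiOH, THF/H2O, 0 °C) gives 16. This replaces steps 6 to 8.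

**Step 9 (chain extension).**
- What may go wrong: the imidazolide has a doubly activated methylene, so enolisation to a ketene and self-condensation may outrun C-acylation by the magnesium malonate.
- Fallback, from 16 back to 20, changing the two-carbon donor and the acyl-transfer mechanism: coupling of 16 with Meldrum's acid (N,N'-dicyclohexylcarbodiimide, 4-dimethylaminopyridine, CH2Cl2, 0 °C) gives the acyl Meldrum's acid F8. Heating F8 in MeOH/toluene releases acetone and CO2 by way of the acylketene, which methanol traps as 20.

## Further compounds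

F1 | step 10 | (2R,3R)-3-[4-(benzyloxy)-3-methoxyphenyl]-2-[(benzyloxy)methyl]-8-methoxy-2,3-dihydro-1,4-benzodioxine-6-carboxylic acid (BD–CO2H) | COc1cc([C@H]2Oc3cc(C(=O)O)cc(OC)c3O[C@@H]2COCc2ccccc2)ccc1OCc1ccccc1
F2 | step 10 | BD–COCl, the acid chloride of F1 | COc1cc([C@H]2Oc3cc(C(=O)Cl)cc(OC)c3O[C@@H]2COCc2ccccc2)ccc1OCc1ccccc1
F3 | step 10 | 1-BD-3-(2,4,6-trihydroxyphenyl)propane-1,3-dione | COc1cc([C@H]2Oc3cc(C(=O)CC(=O)c4c(O)cc(O)cc4O)cc(OC)c3O[C@@H]2COCc2ccccc2)ccc1OCc1ccccc1
F4 | step 5 | methyl 4-{[(1R,2R)-3-(benzyloxy)-1-[4-(benzyloxy)-3-methoxyphenyl]-1-hydroxypropan-2-yl]oxy}-3-methoxy-5-(4,4,5,5-tetramethyl-1,3,2-dioxaborolan-2-yl)benzoate | COc1cc([C@@H](O)[C@H](Oc2c(B3OC(C)(C)C(C)(C)O3)cc(C(=O)OC)cc2OC)COCc2ccccc2)ccc1OCc1ccccc1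
F5 | step 5 | methyl 4-{[(1R,2R)-3-(benzyloxy)-1-[4-(benzyloxy)-3-methoxyphenyl]-1-hydroxypropan-2-yl]oxy}-3-hydroxy-5-methoxybenzoate | COc1cc([C@@H](O)[C@H](Oc2c(O)cc(C(=O)OC)cc2OC)COCc2ccccc2)ccc1OCc1ccccc1
F6 | step 8 | methyl 7-BD-3,5,7-trioxoheptanoate | COc1cc([C@H]2Oc3cc(C(=O)CC(=O)CC(=O)CC(=O)OC)cc(OC)c3O[C@@H]2COCc2ccccc2)ccc1OCc1ccccc1
F7 | step 8 | methyl (6-BD-4-oxo-4H-pyran-2-yl)acetate | COc1cc([C@H]2Oc3cc(-c4cc(=O)cc(CC(=O)OC)o4)cc(OC)c3O[C@@H]2COCc2ccccc2)ccc1OCc1ccccc1
F8 | step 9 | 5-[(6-BD-4-oxo-4H-pyran-2-yl)acetyl]-2,2-dimethyl-1,3-dioxane-4,6-dione | COc1cc([C@H]2Oc3cc(-c4cc(=O)cc(CC(=O)C5C(=O)OC(C)(C)OC5=O)o4)cc(OC)c3O[C@@H]2COCc2ccccc2)ccc1OCc1ccccc1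
A1 | alternative 1 | 4-{[(2R)-1,3-dihydroxy-1-[3-methoxy-4-(methoxymethoxy)phenyl]propan-2-yl]oxy}-3-methoxy-5-(methoxymethoxy)benzaldehyde (either configuration at the carbinol carbon) | COCOc1ccc(C(O)[C@@H](CO)Oc2c(OC)cc(C=O)cc2OCOC)cc1OC
A2 | alternative 1 | (2R,3R)-3-(4-hydroxy-3-methoxyphenyl)-2-(hydroxymethyl)-8-methoxy-2,3-dihydro-1,4-benzodioxine-6-carbaldehyde | COc1cc([C@H]2Oc3cc(C=O)cc(OC)c3O[C@@H]2CO)ccc1O
A3 | alternative 2 | methyl 4-bromo-3-hydroxy-5-methoxybenzoate | COC(=O)c1cc(O)c(Br)c(OC)c1
A4 | alternative 2 | ethyl (2S,3S)-3-[3-methoxy-4-(methoxymethoxy)phenyl]oxirane-2-carboxylate (cis) | CCOC(=O)[C@H]1O[C@H]1c1ccc(OCOC)c(OC)c1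
A5 | alternative 2 | 2-ethyl 6-methyl (2S,3R)-8-methoxy-3-[3-methoxy-4-(methoxymethoxy)phenyl]-2,3-dihydro-1,4-benzodioxine-2,6-dicarboxylate (trans) | COc1cc([C@H]2Oc3cc(C(=O)OC)cc(OC)c3O[C@@H]2C(=O)OCC)ccc1OCOC
A6 | alternative 3 | 2-iodo-3,5-bis(methoxymethoxy)phenol | Oc1cc(OCOC)cc(OCOC)c1I
A7 | alternative 3 | tert-butyl{[(2R,3R)-6-ethynyl-8-methoxy-3-[3-methoxy-4-(methoxymethoxy)phenyl]-2,3-dihydro-1,4-benzodioxin-2-yl]methoxy}dimethylsilane | COc1cc([C@H]2Oc3cc(C#C)cc(OC)c3O[C@@H]2CO[Si](C)(C)C(C)(C)C)ccc1OCOC
A8 | alternative 3 | 2-[(2R,3R)-2-{[tert-butyl(dimethyl)silyl]oxymethyl}-8-methoxy-3-[3-methoxy-4-(methoxymethoxy)phenyl]-2,3-dihydro-1,4-benzodioxin-6-yl]-5,7-bis(methoxymethoxy)-4H-chromen-4-one | COc1cc([C@H]2Oc3cc(-c4cc(=O)c5c(OCOC)cc(OCOC)cc5o4)cc(OC)c3O[C@@H]2CO[Si](C)(C)C(C)(C)C)ccc1OCOC
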